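Retrosynthesis (quinone numbering: C1 = carbonyl beside the ring CH, C2 = C–OH, C3 = C–octadecyl, C4 = second carbonyl, C5 = C–OMe, C6 = CH): the quinone goes back to its benzene-1,2,4-triol, the oxygen on C1 is traded for an acetyl group, and the ring is then cut at C5–C6 and C1–C2 together, leaving a C2–C3–C4–C5 diene and a C1/C6 ynone; the C3–octadecyl bond is cut last.
Enabling feature: ring atoms C2(OH)–C3(alkyl)–C4(=O)–C5(OMe) are, atom for atom, the ester carbon, α-carbon, ketone carbon and MeO–CH2 carbon of an α-alkylated methyl 4-methoxy-3-oxobutanoate. Its bis(silyl) dienol ether is a 1,3-diene whose donor end (C5) and acceptor end (C2) match the β- and α-carbons of but-3-yn-2-one, so the OMe/OH difference of the target is built in.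
Forward: alkylation joins the C18 chain; two silylations give the diene; one Diels–Alder/aromatization closes the only ring as an acetylresorcinol; Dakin oxidation swaps the acetyl helper for the C1 oxygen and air sets the quinone level.
Stereochemistry: the target has no stereocentre; sp3 centres and enol-ether geometries met on the way are not controlled and are erased on aromatization.

Key step: step 4

Remark on the chemistry: enol-ether double bonds of the silylated intermediates are written without descriptors because their geometry is not controlled and is of no consequence; the bis(silyl) diene cannot be distilled and is assumed to be usable crude after filtration of the salts under argon.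

Step 1
Reactants: 1 methyl 4-methoxy-3-oxobutanoate; 2 1-iodooctadecane
Product: 4 methyl 2-(methoxyacetyl)icosanoate, via sodium enolate 3 (not isolated)
Conditions: NaH, THF–DMF, 0 °C; then 2, 60 °C
Reagents that add atoms: none
Why: Acetoacetic ester alkylation, in which the sodium enolate of the β-keto ester should undergo SN2 C-alkylation at the doubly activated carbon with the primary iodide, the new stereocentre arising as a racemate that is removed again in step 2.

Step 2
Reactants: 4 methyl 2-(methoxyacetyl)icosanoate
Product: 5 methyl 2-[2-methoxy-1-(trimethylsilyloxy)ethylidene]icosanoate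
Conditions: Me3SiCl, Et3N, toluene, rt
Reagents that add atoms: chlorotrimethylsilane, C[Si](C)(C)Cl
Why: Silyl enol ether formation by soft enolization, since the β-keto ester is acidic enough for Et3N and the silicon electrophile should go to the ketone oxygen to give the conjugated β-silyloxy enoate, as in the first stage of the usual preparation of 1-alkoxy-1,3-bis(silyloxy)dienes.

Step 3
Reactants: 5 methyl 2-[2-methoxy-1-(trimethylsilyloxy)ethylidene]icosanoate
Product: 7 1,4-dimethoxy-2-octadecyl-1,3-bis(trimethylsilyloxy)buta-1,3-diene, via lithium dienolate 6 (not isolated)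
Conditions: LiN(iPr)2, THF, −78 °C; then Me3SiCl, −78 °C → rt; salts filtered off under argon, used crude
Reagents that add atoms: chlorotrimethylsilane, C[Si](C)(C)Cl
Why: Vinylogous (γ) deprotonation of the β-silyloxy enoate at the MeO–CH2 group gives the extended ester dienolate, and kinetic O-silylation of this hard oxygen nucleophile should deliver the ketene silyl acetal diene (second stage of the standard bis(silyl enol ether) synthesis).

Step 4
Reactants: 7 1,4-dimethoxy-2-octadecyl-1,3-bis(trimethylsilyloxy)buta-1,3-diene; 8 but-3-yn-2-one
Product: 10 1-(2,4-dihydroxy-5-methoxy-3-octadecylphenyl)ethan-1-one, via cycloadduct 9 (not isolated)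
Conditions: toluene, rt → 90 °C (sealed); then 1 M HCl, THF, rt
Reagents that add atoms: none
Why: Normal-electron-demand Diels–Alder reaction in which the electron-rich diene C(OMe)(OSiMe3)=C(C18H37)–C(OSiMe3)=CH(OMe) of 7 adds across the triple bond of ynone 8, most likely asynchronously, the bond from the MeO–CH= terminus to the alkyne CH leading and the bond from the ketene acetal carbon to the acetyl-bearing carbon following, to give cyclohexa-1,4-diene 9. The closest known reaction type is the cycloaddition–aromatization of 1-alkoxy-1,3-bis(silyloxy)- and 1,1-dialkoxy-3-silyloxybuta-1,3-dienes with acetylenic ketones and esters, which gives resorcinol derivatives. The only ring of the target is closed here as a six-membered carbocycle by an intermolecular [4+2] cycloaddition, both ring bonds (C5–C6 and C1–C2 of the later quinone) forming in the same step. Adduct 9 carries two sp3 ring carbons as an uncontrolled mixture and neither survives, since acid removes both silyl groups, the hemiketal expels methanol and the dienone enolizes to the arene, so no stereocentre has to be controlled. The step needs one regiochemistry, which the substrate secures because the MeO–CH= carbon is the vinylogous donor end of the silyl dienolate and meets the β-carbon of the ynone while the former ester carbon is the acceptor end and meets the α-carbon; it also needs aromatization with the ring methoxy group kept, which is secured because the CH(OMe) carbon gives up its only hydrogen on enolization whereas the ketal carbon has none and must lose methanol.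

Step 5
Reactants: 10 1-(2,4-dihydroxy-5-methoxy-3-octadecylphenyl)ethan-1-one
Product: 13 Irisoquin (2-hydroxy-5-methoxy-3-octadecylcyclohexa-2,5-diene-1,4-dione), via aryl acetate 11 (not isolated), via triol 12 (not isolated)
Conditions: H2O2 (30% aq), NaOH, THF–MeOH–H2O, 0 °C → rt, under argon; then HCl (aq); then air, EtOAc, rt
Reagents that add atoms: hydrogen peroxide, OO
Why: Dakin oxidation, in which hydroperoxide adds to the aryl ketone and the electron-rich aryl group with ortho- and para-oxido substituents migrates to oxygen to give the aryl acetate, whose saponification frees the benzene-1,2,4-triol, and this hydroxyhydroquinone should autoxidize in air to the 2-hydroxy-1,4-benzoquinone with the methoxy group untouched.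

Compound list
1 | methyl 4-methoxy-3-oxobutanoate | COCC(=O)CC(=O)OC | starting material
2 | 1-iodooctadecane | CCCCCCCCCCCCCCCCCCI | starting material
3 | sodium (Z)-1,4-dimethoxy-4-oxobut-2-en-2-olate (sodium enolate of 1, formed in the flask) | [Na+].COC/C([O-])=C/C(=O)OC | intermediate
4 | methyl 2-(methoxyacetyl)icosanoate, racemic (= methyl 4-methoxy-2-octadecyl-3-oxobutanoate) | CCCCCCCCCCCCCCCCCCC(C(=O)COC)C(=O)OC | intermediate
5 | methyl 2-[2-methoxy-1-(trimethylsilyloxy)ethylidene]icosanoate (double-bond geometry not controlled) | CCCCCCCCCCCCCCCCCCC(C(=O)OC)=C(COC)O[Si](C)(C)C | intermediate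
6 | lithium 1,4-dimethoxy-2-octadecyl-3-(trimethylsilyloxy)buta-1,3-dien-1-olate (formed in the flask, geometry not controlled) | [Li+].CCCCCCCCCCCCCCCCCCC(C(=COC)O[Si](C)(C)C)=C([O-])OC | intermediate
7 | 1,4-dimethoxy-2-octadecyl-1,3-bis(trimethylsilyloxy)buta-1,3-diene (geometry not controlled) | CCCCCCCCCCCCCCCCCCC(C(=COC)O[Si](C)(C)C)=C(OC)O[Si](C)(C)C | intermediate
8 | but-3-yn-2-one | CC(=O)C#C | starting material
9 | 1-[3,6-dimethoxy-5-octadecyl-4,6-bis(trimethylsilyloxy)cyclohexa-1,4-dien-1-yl]ethan-1-one (mixture of diastereomers, formed in the flask) | CC(=O)C1=CC(OC)C(O[Si](C)(C)C)=C(CCCCCCCCCCCCCCCCCC)C1(OC)O[Si](C)(C)C | intermediate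
10 | 1-(2,4-dihydroxy-5-methoxy-3-octadecylphenyl)ethan-1-one | CC(=O)c1cc(OC)c(O)c(CCCCCCCCCCCCCCCCCC)c1O | intermediate
11 | 2,4-dihydroxy-5-methoxy-3-octadecylphenyl acetate (formed in the flask) | CC(=O)Oc1cc(OC)c(O)c(CCCCCCCCCCCCCCCCCC)c1O | intermediate
12 | 5-methoxy-3-octadecylbenzene-1,2,4-triol (formed in the flask) | COc1cc(O)c(O)c(CCCCCCCCCCCCCCCCCC)c1O | intermediate
13 | Irisoquin, 2-hydroxy-5-methoxy-3-octadecylcyclohexa-2,5-diene-1,4-dione | CCCCCCCCCCCCCCCCCCC1=C(O)C(=O)C=C(OC)C1=O | target

Total step count: 5. Longest linear sequence: 5 steps (1 → 4 → 5 → 7 → 10 → 13).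

Steps most likely to fail

Step 4. The cycloaddition may be too slow for a diene substituted at every carbon, so that loss of the silyl groups or a conjugate addition that stops before ring closure takes over. The fallback replaces ring construction by chemistry on a preformed arene; it sets out from 2 and returns to the route at 13. Commercial 1,2,4,5-tetramethoxybenzene (COc1cc(OC)c(OC)cc1OC) is lithiated between two methoxy groups (n-BuLi, TMEDA, THF, 0 °C) to (2,3,5,6-tetramethoxyphenyl)lithium F1, which is alkylated with 2 to give 1,2,4,5-tetramethoxy-3-octadecylbenzene F2. Oxidative demethylation with (NH4)2Ce(NO3)6 in MeCN–H2O should give 2,5-dimethoxy-3-octadecylcyclohexa-2,5-diene-1,4-dione F3. Aqueous NaOH followed by HCl should hydrolyse both vinylogous esters to 2,5-dihydroxy-3-octadecylcyclohexa-2,5-diene-1,4-dione F4. Acid-catalysed etherification (MeOH, cat. H2SO4, reflux) should then methylate the less hindered vinylogous acid, the one flanking the ring CH, to give 13.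

Step 5. The alkaline peroxide may go on to attack the very electron-rich triol or the quinone as it forms (ring cleavage), or the aryl migration may lag for a hydrogen-bonded ketone. The fallback uses a peracid Baeyer–Villiger oxidation on a protected arene; it sets out from 10 and returns to the route at 12. Both phenols are benzylated (BnBr, K2CO3, DMF, 60 °C) to 1-[2,4-bis(benzyloxy)-5-methoxy-3-octadecylphenyl]ethan-1-one F5. mCPBA (NaHCO3, CH2Cl2, rt) should insert oxygen on the aryl side to give 2,4-bis(benzyloxy)-5-methoxy-3-octadecylphenyl acetate F6. K2CO3 in MeOH removes the acetyl group to give 2,4-bis(benzyloxy)-5-methoxy-3-octadecylphenol F7. Hydrogenolysis (H2, Pd/C, EtOAc) frees triol 12, which is oxidized by air to 13 under neutral conditions as at the end of step 5.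

Step 1. O-alkylation and a second alkylation may compete with a slow substitution on the waxy long-chain iodide. The fallback uses condensation and reduction in place of substitution; it sets out from 1 and returns to the route at 4. Knoevenagel condensation of 1 with commercial octadecanal (CCCCCCCCCCCCCCCCCC=O; piperidine, AcOH, CH2Cl2, 0 °C → rt) should give methyl 2-(methoxyacetyl)icos-2-enoate F8 as an E/Z mixture, and hydrogenation of its electron-poor double bond (H2, Pd/C, EtOAc) should give 4. Steps 2 and 3 follow a standard two-stage protocol and are judged safer; should the diene not be obtainable, the fallback given for step 4 bypasses it as well.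

Further compounds
F1 | step 4 | (2,3,5,6-tetramethoxyphenyl)lithium | [Li]c1c(OC)c(OC)cc(OC)c1OC
F2 | step 4 | 1,2,4,5-tetramethoxy-3-octadecylbenzene | COc1cc(OC)c(OC)c(CCCCCCCCCCCCCCCCCC)c1OC
F3 | step 4 | 2,5-dimethoxy-3-octadecylcyclohexa-2,5-diene-1,4-dione | CCCCCCCCCCCCCCCCCCC1=C(OC)C(=O)C=C(OC)C1=O
F4 | step 4 | 2,5-dihydroxy-3-octadecylcyclohexa-2,5-diene-1,4-dione | CCCCCCCCCCCCCCCCCCC1=C(O)C(=O)C=C(O)C1=O
F5 | step 5 | 1-[2,4-bis(benzyloxy)-5-methoxy-3-octadecylphenyl]ethan-1-one | CC(=O)c1cc(OC)c(OCc2ccccc2)c(CCCCCCCCCCCCCCCCCC)c1OCc3ccccc3
F6 | step 5 | 2,4-bis(benzyloxy)-5-methoxy-3-octadecylphenyl acetate | CC(=O)Oc1cc(OC)c(OCc2ccccc2)c(CCCCCCCCCCCCCCCCCC)c1OCc3ccccc3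
F7 | step 5 | 2,4-bis(benzyloxy)-5-methoxy-3-octadecylphenol | Oc1cc(OC)c(OCc2ccccc2)c(CCCCCCCCCCCCCCCCCC)c1OCc3ccccc3
F8 | step 1 | methyl 2-(methoxyacetyl)icos-2-enoate (E/Z mixture) | CCCCCCCCCCCCCCCCCC=C(C(=O)COC)C(=O)OC
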